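The route rests on cutting the bond between the ester carbonyl carbon and C2 of the naphthalene. A palladium-catalysed three-component alkoxycarbonylation unites a 4-aryl-2-naphthyl triflate, carbon monoxide and the free secondary hydroxyl of tribenzyl-protected (R)-danshensu. It makes the C2–C(=O) and C(=O)–O bonds in one operation. The step exploits the carbonyl as a one-carbon bridge between an unhindered ring position (C2, flanked by C1–H and C3–H) and the carbinol oxygen. The carbinol C–O bond is never touched, so the (R) centre is carried through. The triflate oxygen comes directly from the cationic arylacetyl chloride/arylalkyne annulation that builds the substituted naphthalene ring.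

Key step: step 4

Assumption: CIP analysis of the target's only stereocentre gives (R), the configuration of natural danshensu. Sodium (R)-danshensu is therefore taken as a commercial single enantiomer (chiral pool).

Step 1
Reactants: 1 (3,4-dimethoxyphenyl)acetyl chloride; 2 4-ethynyl-1,2-dimethoxybenzene
Product: 4 naphthol 4-(3,4-dimethoxyphenyl)-6,7-dimethoxynaphthalen-2-ol, via keto tautomer 4-(3,4-dimethoxyphenyl)-6,7-dimethoxynaphthalen-2(1H)-one 3 (not isolated)
Conditions: AlCl3 (2 equiv), CH2Cl2, −20 → 0 °C; then cold aq. HCl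
Reagents that add atoms: none
Why: Friedel–Crafts-type acylation of the terminal alkyne carbon by the acylium ion of 1 gives an aryl-stabilised vinyl cation that closes the six-membered ring on the veratryl carbon para to the 3-methoxy group, and ketone 3 tautomerises to the aromatic naphthol (known arylacetyl chloride/alkyne 2-naphthol annulation; no stereocentre is formed).

Step 2
Reactants: 4 naphthol 4-(3,4-dimethoxyphenyl)-6,7-dimethoxynaphthalen-2-ol
Product: 5 naphthyl triflate 4-(3,4-dimethoxyphenyl)-6,7-dimethoxynaphthalen-2-yl trifluoromethanesulfonate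
Conditions: Tf2O, pyridine, CH2Cl2, 0 °C
Reagents that add atoms: triflic anhydride, O=S(=O)(OS(=O)(=O)C(F)(F)F)C(F)(F)F
Why: O-sulfonylation of the only free hydroxyl with triflic anhydride is a standard aryl triflate formation, and the four methyl ethers are inert.

Step 3
Reactants: 6 sodium (R)-danshensu, sodium (2R)-3-(3,4-dihydroxyphenyl)-2-hydroxypropanoate
Product: 7 benzyl (2R)-3-[3,4-bis(benzyloxy)phenyl]-2-hydroxypropanoate
Conditions: BnBr (3.3 equiv), K2CO3, DMF, rt, Ar
Reagents that add atoms: benzyl bromide, BrCc1ccccc1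
Why: In this Williamson-type O-alkylation carbonate deprotonates only the two phenols, which are benzylated together with the carboxylate, while the far less acidic secondary alcohol stays free and the chiral-pool (R) centre is not touched.

Step 4
Reactants: 5 naphthyl triflate 4-(3,4-dimethoxyphenyl)-6,7-dimethoxynaphthalen-2-yl trifluoromethanesulfonate; 7 benzyl (2R)-3-[3,4-bis(benzyloxy)phenyl]-2-hydroxypropanoate; 8 carbon monoxide
Product: 11 protected ester benzyl (2R)-3-[3,4-bis(benzyloxy)phenyl]-2-{[4-(3,4-dimethoxyphenyl)-6,7-dimethoxynaphthalene-2-carbonyl]oxy}propanoate, via aroylpalladium(II) triflate complex 9 (not isolated), via 1-aroyl-4-(dimethylamino)pyridinium triflate 10 (not isolated)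
Conditions: Pd(OAc)2 (5 mol %), Xantphos (6 mol %), CO (1 atm), Et3N (2 equiv), DMAP (20 mol %), 4 Å MS, toluene, 80 °C; 7 in slight excess
Reagents that add atoms: carbon monoxide (8), [C-]#[O+]
Why: Pd(0) inserts into the C2–OTf bond of 5, CO 8 inserts into the naphthyl–Pd bond to make the new C2–C(=O) bond in aroylpalladium complex 9, DMAP takes over the acyl group as aroylpyridinium triflate 10, and the secondary hydroxyl of 7 is acylated while Et3N takes up the triflic acid and Pd(0) is released. The closest known reaction type is the palladium-catalysed alkoxycarbonylation (carbonylative esterification) of aryl triflates, here run with a near-stoichiometric complex secondary alcohol and a nucleophilic acyl-transfer co-catalyst. No ring is closed and no new stereocentre is made; the (R) centre of 7 reacts only at its O–H bond, so its configuration is retained, and the weak amine base in toluene should not enolise the α-acyloxy ester. Chemoselectivity is needed at two points and is built into the substrates: the triflate is the only C–X bond of 5 that Pd(0) can enter, and the carbinol is the only free nucleophile of 7 because both phenols and the acid are benzylated. C2 has hydrogen on both neighbours (C1 and C3), so oxidative addition and CO insertion are not hindered by the C4 aryl group, and molecular sieves suppress hydrolysis of 9 and 10 to the acid.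

Step 5
Reactants: 11 protected ester benzyl (2R)-3-[3,4-bis(benzyloxy)phenyl]-2-{[4-(3,4-dimethoxyphenyl)-6,7-dimethoxynaphthalene-2-carbonyl]oxy}propanoate
Product: 12 eritrichin, (2R)-3-(3,4-dihydroxyphenyl)-2-{[4-(3,4-dihydroxyphenyl)-6,7-dihydroxynaphthalene-2-carbonyl]oxy}propanoic acid
Conditions: BBr3 (12 equiv), pentamethylbenzene (6 equiv), CH2Cl2, −78 → 0 °C; then ice–water; reversed-phase purification under Ar
Reagents that add atoms: none
Why: Lewis-acid ether cleavage with BBr3 removes the four aryl methyl ethers, the two aryl benzyl ethers and the benzyl ester by alkyl–oxygen scission, pentamethylbenzene traps the benzyl cations before they can alkylate the catechol rings, and the naphthoate ester of a secondary, carbonyl-deactivated carbinol and its (R) centre should survive at or below 0 °C.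

Compound list
1 | (3,4-dimethoxyphenyl)acetyl chloride | COc1ccc(CC(=O)Cl)cc1OC | starting material
2 | 4-ethynyl-1,2-dimethoxybenzene | C#Cc1ccc(OC)c(OC)c1 | starting material
3 | 4-(3,4-dimethoxyphenyl)-6,7-dimethoxynaphthalen-2(1H)-one | O=C1C=C(c2ccc(OC)c(OC)c2)c2cc(OC)c(OC)cc2C1 | intermediate
4 | 4-(3,4-dimethoxyphenyl)-6,7-dimethoxynaphthalen-2-ol | Oc1cc(-c2ccc(OC)c(OC)c2)c2cc(OC)c(OC)cc2c1 | intermediate
5 | 4-(3,4-dimethoxyphenyl)-6,7-dimethoxynaphthalen-2-yl trifluoromethanesulfonate | O=S(=O)(Oc1cc(-c2ccc(OC)c(OC)c2)c2cc(OC)c(OC)cc2c1)C(F)(F)F | intermediate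
6 | sodium (2R)-3-(3,4-dihydroxyphenyl)-2-hydroxypropanoate (sodium (R)-danshensu) | O[C@H](Cc1ccc(O)c(O)c1)C(=O)[O-].[Na+] | starting material
7 | benzyl (2R)-3-[3,4-bis(benzyloxy)phenyl]-2-hydroxypropanoate | O[C@H](Cc1ccc(OCc2ccccc2)c(OCc2ccccc2)c1)C(=O)OCc1ccccc1 | intermediate
8 | carbon monoxide | [C-]#[O+] | starting material
9 | [4-(3,4-dimethoxyphenyl)-6,7-dimethoxy-2-naphthoyl]palladium(II) triflate (Xantphos ligand omitted from the SMILES) | O=C([Pd]OS(=O)(=O)C(F)(F)F)c1cc(-c2ccc(OC)c(OC)c2)c2cc(OC)c(OC)cc2c1 | intermediate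
10 | 1-[4-(3,4-dimethoxyphenyl)-6,7-dimethoxy-2-naphthoyl]-4-(dimethylamino)pyridinium triflate | CN(C)c1cc[n+](C(=O)c2cc(-c3ccc(OC)c(OC)c3)c3cc(OC)c(OC)cc3c2)cc1.[O-]S(=O)(=O)C(F)(F)F | intermediate
11 | benzyl (2R)-3-[3,4-bis(benzyloxy)phenyl]-2-{[4-(3,4-dimethoxyphenyl)-6,7-dimethoxynaphthalene-2-carbonyl]oxy}propanoate | O=C(O[C@H](Cc1ccc(OCc2ccccc2)c(OCc2ccccc2)c1)C(=O)OCc1ccccc1)c1cc(-c2ccc(OC)c(OC)c2)c2cc(OC)c(OC)cc2c1 | intermediate
12 | eritrichin, (2R)-3-(3,4-dihydroxyphenyl)-2-{[4-(3,4-dihydroxyphenyl)-6,7-dihydroxynaphthalene-2-carbonyl]oxy}propanoic acid | O=C(O[C@H](Cc1ccc(O)c(O)c1)C(=O)O)c1cc(-c2ccc(O)c(O)c2)c2cc(O)c(O)cc2c1 | target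

Total step count: 5. Longest linear sequence: 4 (steps 1, 2, 4, 5); step 3 is the one-step side branch.

Steps most likely to fail

Step 4. Acyl transfer to the hindered, electron-poor α-hydroxy ester may be too slow. Hydrolysis by adventitious water, reduction of the triflate, or slow epimerisation on prolonged heating could then take over. The fallback separates C–C from C–O bond formation.
- It sets out from 5. Hydroxycarbonylation (Pd(OAc)2, dppf, KOAc, CO 1 atm, DMSO, 60 °C, aqueous work-up) should give 4-(3,4-dimethoxyphenyl)-6,7-dimethoxy-2-naphthoic acid F1.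
- F1 is esterified with 7 under Steglich conditions (EDC·HCl, DMAP, CH2Cl2, 0 °C → rt) with retention at the carbinol, and the route is rejoined at 11.

Step 1. Several processes may erode the annulation: loss of CO from the electron-rich arylacetyl cation, cationic oligomerisation of the electron-rich alkyne, capture of the vinyl cation by chloride, and Lewis-acid demethylation. The fallback installs the C2 oxygen afterwards by C–H functionalisation.
- It sets out from 2. Catalytic acid benzannulation with commercial (3,4-dimethoxyphenyl)acetaldehyde (FeCl3 10 mol %, 1,2-dichloroethane, rt) should give 1-(3,4-dimethoxyphenyl)-6,7-dimethoxynaphthalene F2.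
- Sterically controlled iridium-catalysed C–H borylation ([Ir(OMe)(cod)]2, dtbpy, B2pin2, THF, 80 °C) should attack the only ring C–H with hydrogen on both neighbours. This gives 2-[4-(3,4-dimethoxyphenyl)-6,7-dimethoxynaphthalen-2-yl]-4,4,5,5-tetramethyl-1,3,2-dioxaborolane F3.
- Oxidation of F3 (H2O2, NaOH, THF, 0 °C) comes back to the route at 4.

Step 5. Possible problems are incomplete demethylation, C-benzylation of the catechol rings, Lewis-acid scission of the naphthoate ester, and air oxidation of the hexaphenol during work-up. The fallback exchanges the protecting groups before the coupling, so that the last step is a neutral hydrogenolysis.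
- It sets out from 5. BBr3 (CH2Cl2, −78 → 0 °C; the aryl triflate is inert) should give 4-(3,4-dihydroxyphenyl)-6,7-dihydroxynaphthalen-2-yl trifluoromethanesulfonate F4.
- BnBr and K2CO3 in acetone should give 4-[3,4-bis(benzyloxy)phenyl]-6,7-bis(benzyloxy)naphthalen-2-yl trifluoromethanesulfonate F5.
- The carbonylation of step 4 with 7 and 8 should give the heptabenzyl ester benzyl (2R)-2-({4-[3,4-bis(benzyloxy)phenyl]-6,7-bis(benzyloxy)naphthalene-2-carbonyl}oxy)-3-[3,4-bis(benzyloxy)phenyl]propanoate F6.
- H2 (1 atm) over Pd/C in THF/MeOH comes back to the route at 12.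

Further compounds
F1 | step 4 | 4-(3,4-dimethoxyphenyl)-6,7-dimethoxy-2-naphthoic acid | O=C(O)c1cc(-c2ccc(OC)c(OC)c2)c2cc(OC)c(OC)cc2c1
F2 | step 1 | 1-(3,4-dimethoxyphenyl)-6,7-dimethoxynaphthalene | COc1ccc(-c2cccc3cc(OC)c(OC)cc23)cc1OC
F3 | step 1 | 2-[4-(3,4-dimethoxyphenyl)-6,7-dimethoxynaphthalen-2-yl]-4,4,5,5-tetramethyl-1,3,2-dioxaborolane | CC1(C)OB(c2cc(-c3ccc(OC)c(OC)c3)c3cc(OC)c(OC)cc3c2)OC1(C)C
F4 | step 5 | 4-(3,4-dihydroxyphenyl)-6,7-dihydroxynaphthalen-2-yl trifluoromethanesulfonate | O=S(=O)(Oc1cc(-c2ccc(O)c(O)c2)c2cc(O)c(O)cc2c1)C(F)(F)F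
F5 | step 5 | 4-[3,4-bis(benzyloxy)phenyl]-6,7-bis(benzyloxy)naphthalen-2-yl trifluoromethanesulfonate | O=S(=O)(Oc1cc(-c2ccc(OCc3ccccc3)c(OCc3ccccc3)c2)c2cc(OCc3ccccc3)c(OCc3ccccc3)cc2c1)C(F)(F)F
F6 | step 5 | benzyl (2R)-2-({4-[3,4-bis(benzyloxy)phenyl]-6,7-bis(benzyloxy)naphthalene-2-carbonyl}oxy)-3-[3,4-bis(benzyloxy)phenyl]propanoate | O=C(O[C@H](Cc1ccc(OCc2ccccc2)c(OCc2ccccc2)c1)C(=O)OCc1ccccc1)c1cc(-c2ccc(OCc3ccccc3)c(OCc3ccccc3)c2)c2cc(OCc3ccccc3)c(OCc3ccccc3)cc2c1
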